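A ratio of forward to back rate loses the time, so I began with that ratio for the first step, in three flasks that differ in temperature.

    G + L ⇌ G.L (K1 = 3.1 M⁻¹, k1 = 0.0017 M⁻¹ s⁻¹, Ea1 = 66.0 kJ mol⁻¹, ΔH1 = −28.0 kJ mol⁻¹)
    G + L ⇌ J (K2 = 56 M⁻¹, k2 = 2.7 × 10⁻⁵ M⁻¹ s⁻¹, Ea2 = 84.0 kJ mol⁻¹, ΔH2 = −24.0 kJ mol⁻¹)
    G.L + X ⇌ J + X, rate k3*[X]*[G.L] forward; the back reaction follows from the equilibrium constant (k3 = 0.020 M⁻¹ s⁻¹, Ea3 = 46.0 kJ mol⁻¹)
    L + Q → X + D (k4 = 6.8 × 10⁻⁵ M⁻¹ s⁻¹, Ea4 = 77.0 kJ mol⁻¹)
    2 L → L2 (k5 = 2.4 × 10⁻⁶ M⁻¹ s⁻¹, Ea5 = 67.0 kJ mol⁻¹)
    (constants at 35 °C)

in all of them: G 1.0 M; L 0.500 M; Q 3.7 mM; time 6.0 d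

| charge | temperature |
|---|---|
| cedar | 35 °C |
| alder | −25 °C |
| birch | 5 °C |

* which flask leads in amount of G.L, in percent of the G charged ("all alike" within 1.5 percentage points) (cedar / alder / birch / all alike)
* how much G.L is there at the end, in percent of the G charged: cedar
* how much G.L is there at the end, in percent of the G charged: alder
* how much G.L is there at the end, in percent of the G charged: birch

- for a step with 2 of a species take k times the square, and two of it per event
- at 35 °C the constants are as listed, elsewhere as the activation energies and enthalpies make them

L was the limiting reagent, 0.500 M against 1.0 M of G, so I kept my ledger in L, starting with birch. When the forward and back rates of the first step are equal, time drops out and [G.L]/([G][L]) stands at a fixed value. I called this the balance quotient, the first step's equilibrium constant carried to the flask's temperature, and in birch it is 10.1 M⁻¹. I could use it from the start of the ledger because the forward half-life of L, 0.0759 d at the full charge of G, is shorter than the run.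

With no J, the quotient put 42.6% of G into G.L and left 0.0737 M of L free. At that free L, about 10.2% of Q became X by the end. Growing steadily, that X drew 0.120 M of J out of G.L, and the second step added 0.0172 M, making 0.137 M of J. Taking that off both charges and applying the quotient again gave G.L 30.8%, with 0.0550 M of L free. The pairing of two L took about 8.06 × 10⁻⁴ M, less than the charge, and the books closed.

In cedar, full balance of the first two steps binds 0.484 M of L. Even with free L held at the low amount that remains, my estimate for the growing X gave G.L a half-life of 1.52 d, shorter than the run. I therefore closed that ledger at full balance, with J over G.L at 18.1, which leaves G.L 2.54%. In alder, even with L kept at its full charge, my estimate had the fourth step turn 1.23% of Q into X by the end, and X growing steadily at that pace took 0.308% of G.L on to J, far less than the whole of it, so I set the third step aside. Plain second-order growth with the back step ignored then gave 36.7%. The balance quotient in alder is 43.5 M⁻¹, so at that amount of G.L the back rate was 0.101 of the forward rate, which I accepted for this estimate. My order was alder, birch, cedar.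

The forecast named alder, with 2.5%, 36% and 33% for cedar, alder and birch, holding that in alder “G.L is limited only by its slow second-order formation”.

The simulation puts alder ahead, with 2.50%, 36.0% and 31.3%. In birch the first step relaxes in 0.107 d, against 16.5 d for the second. The quotient times the final readings of G and L gives 31.5%, beside the 31.3% found, while J stands at 13.0% of the G charged, against my 0.137 M in a flask of 1.0 M. Now take birch with 0.25 M of G, where L is in excess at 2.00 equiv: the same quotient on its readings of G and L gives 36.0% of that G as G.L. The computed result is 33.6%.

(The constants used here were drawn at random within sensible limits; what happens was integrated by code.)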